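in all of them: starting material 0.37 M (fed, over 2.5 min)
- Sunday's: reagent 0.21 M; run made earlier; the fed solution adds 0.50 times the starting volume
- Monday's: reagent 0.34 M; run made earlier; the fed solution adds 0.50 times the starting volume
- Tuesday's: reagent 0.66 M; run made earlier; the fed solution adds 0.50 times the starting volume
- eta: reagent 0.555 M; the fed solution adds 0.50 times the starting volume; time 5.0 min
- gamma: reagent 0.185 M; the fed solution adds 0.50 times the starting volume; time 5.0 min

| run | time / min | double product / % | mono adduct / % |
|---|---|---|---|
| Sunday's | 0.417 | 2 | 0 |
| Sunday's | 1.33 | 17 | 7 |
| Sunday's | 2.50 | 20 | 5 |
| Sunday's | 4.00 | 17 | 13 |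
| Sunday's | 5.00 | 20 | 12 |
| Monday's | 0.417 | 8 | 1 |
| Monday's | 0.833 | 14 | 6 |
| Monday's | 1.33 | 28 | 9 |
| Monday's | 2.50 | 34 | 8 |
| Monday's | 5.00 | 36 | 11 |
| Tuesday's | 0.417 | 13 | 3 |
| Tuesday's | 0.833 | 25 | 7 |
| Tuesday's | 1.33 | 42 | 5 |
| Tuesday's | 2.50 | 71 | 11 |
| Tuesday's | 5.00 | 80 | 12 |

(readings scatter by 1.5 percentage points)

- mono adduct is meant together with its crystals
- every charge counts on the volume at the start, and the solution that is fed holds the whole dose
- solid, in amounts per volume of the solution: crystals
- steps that have been proposed: starting material + reagent -> mono adduct; starting material + reagent -> other mono adduct; reagent + mono adduct -> double product; reagent + other mono adduct -> double product; crystals <-> mono adduct; mono adduct <-> isomer of the product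
- percentages count the whole charge, also what has not yet gone in

1. which of these holds the largest part of the starting material at the end of eta (mono adduct / starting material / other mono adduct / double product)
2. which of these holds the largest part of the starting material at the end of gamma (mono adduct / starting material / other mono adduct / double product)
3. final double product in gamma, as a percentage of the starting material charged

1. One unit served me throughout: the charge of starting material counted as one, with reagent as a fraction of it.

2. Sunday's double product read 20% at 2.50 min and 20% at 5.00 min, so I dropped time from my reckoning. Double product takes two reagent and mono adduct one, so Sunday's last readings demanded 52.0% of the 56.8% offered, and I took reagent as the limiting reagent in Sunday's run.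

3. That left two amounts: the reagent offered, and its cost. Sunday's last reading gave 2.84 of reagent charged per unit of double product formed, which I call the price. Monday's reading gave 2.55, which is less, and Tuesday's gave 2.23.

4. Gamma offers 0.500, which at Sunday's price buys 17.6% double product. I held this a little high, since the read price rose as reagent fell. Each unit of starting material reacted takes at least one reagent, so at least 50.0% stays as starting material in gamma. Eta offers 1.50, which buys 52.9%, more than the remainder, so I chose double product there.

5. The forecast said double product for eta, starting material for gamma, and 17% double product in gamma, below my figure. Its ground: “Scaling Sunday's plateau”.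

6. Eta ended with double product at 64.8%. Gamma ended with starting material at 66.3% and double product at 16.3%, a price of 3.06.

    starting material + reagent → mono adduct (k = 0.260 /M/s)
    starting material + reagent → other mono adduct (k = 0.200 /M/s)
    reagent + mono adduct → double product (k = 0.198 /M/s)
    reagent + other mono adduct → double product (k = 1.02 /M/s)
    crystals ⇌ mono adduct, rate k5*(cs5 - [mono adduct]) while solid is left; crystals form when [mono adduct] > cs5 (solubility = 0.120 M, k = 0.109 /s)
    mono adduct ⇌ isomer of the product (K = 0.450, k = 0.00984 /s)

In gamma at 0.713 min, dissolved mono adduct had a half-life of 0.72 min by its step to double product, shorter than reagent's 1.5 min by its step to other mono adduct. At 2.50 min in gamma, the step to mono adduct had 99.9% of its turnover behind it, and reagent stood at 0.101% of its own charge.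

In a neighbour of gamma, charged with 0.63 M starting material, 0.294 equiv of reagent buys 10.3% double product at Sunday's price. That neighbour flask gave 8.80%.

The data were generated by integration from invented constants.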